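The 3 questions below ask for two orders and one yield, and one number counted from the target readings serves the reckoning.

| flask | substrate | coupling partner | time |
|---|---|---|---|
| blue | 0.400 M | 0.480 M |  |
| ochre | 0.240 M | 0.320 M |  |
| grey | 0.200 M | 0.480 M |  |
| teal | 0.110 M | 0.480 M | 53 min |

- blue run (time / min: [target] / M): 1.9: 0.0306; 5.8: 0.0768; 11: 0.1143; 17: 0.1422; 25: 0.1618; 33: 0.1714; 43: 0.1839; 53: 0.1866
- ochre run (time / min: [target] / M): 1.9: 0.0118; 5.8: 0.0324; 11: 0.0513; 17: 0.0672; 25: 0.0783; 33: 0.0868; 43: 0.0920; 53: 0.0968
- grey run (time / min: [target] / M): 1.9: 0.0167; 5.8: 0.0393; 11: 0.0625; 17: 0.0778; 25: 0.0896; 33: 0.0971; 43: 0.1052; 53: 0.1076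

(each reading ± 0.001 M)

- reaction order in [coupling partner] at the outset, round the charge of the blue run, defined at two percent of the substrate turned into target
- reaction order in [substrate] at the outset, round the charge of the blue run, defined at two percent of the substrate turned into target (one fixed amount of target, the same in the runs compared)
- target in the teal run at 53 min, as a share of the substrate charged

- Overall: substrate + coupling partner -> target.
- Constant volume, constant temperature.
- "The second partner" is coupling partner.
- An order is taken over about fifteen percent of the charge, up and down.

Substrate is charged in a smaller amount than the coupling partner in every flask. The overall equation spends one substrate per target, so the charge minus c(target) stands for c(substrate) as far as that equation holds. The turn is ln(substrate charged / (substrate charged minus c(target))), a quantity counted from target, the species that is read. For a one-way reaction first order in substrate, and while c(coupling partner) stays near its charge, the turn at a given time does not depend on the substrate charge.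

The row at 5.8 min gives turns of 0.213 in blue, 0.219 in grey and 0.145 in ochre. Blue and grey share a partner charge but differ 2.00-fold in substrate, and their turns nearly match, so the order in substrate reads 0.963. Ochre over grey is 0.662 in turn against 0.667 in partner charge, so the order in partner reads 1.01. These readings span wider charges and a later time than the questions name.

The last row gives the yield. The turn at 53 min is 0.772 in grey and 0.628 in blue, so it is higher in grey, the flask with less substrate. Teal has the same partner charge, and a straight line in substrate charge through these two turns gives teal 0.837, which is a share of 56.7%.

The forecast gives orders of 1 (0.8 to 1.2) in partner and 1 (0.8 to 1.15) in substrate, and a yield of 55.8% (53.5% to 58%). It reads the plateaus as “a reversible reaction reaching equilibrium”. Its yield lies 0.9 percentage points below the line's.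

The teal run gives 56.8%, with orders of 1.0 in partner and 1.0 in substrate.

    substrate + coupling partner → target + by-product (0.09480 M⁻¹ min⁻¹)
    target + coupling partner → side product (0.01476 M⁻¹ min⁻¹)
    coupling partner → lost reagent (0.03456 min⁻¹)

The fit with a power law gives 61.1% for teal, more than the flask gives. Teal's share is a turn of 0.839, counted from target. In grey, the turn reaches 0.288 at 7.93 min, a pace of 0.0363 min⁻¹. It reaches 0.693 at 35.8 min, a pace of 0.0145 min⁻¹ over that stretch. It then reaches 0.772 at 53 min, a pace of 0.00458 min⁻¹.

All runs are calculated with made-up constants; scatter was added.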